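Both carbocycles are cut at once, across C1–C2 and C5–C10. Ring A carries its oxygen at C3, para to the fusion carbon C10, and C10 bears the oxygenated ring B carbon C9: ring A is thus the "para" adduct of a 2-oxygenated diene (C2–C5) and an enone (C1=C10, carbonyl C9). One intramolecular Diels–Alder reaction of trienone 15 closes rings A and B, sets quaternary C5 and C10, and leaves a C3 silyl enol ether and a C9 ketone for the C4 methyl, the 3-ester and the 8,9-diol. Trienone 15 is an (R)-C7 methyl ester with a vinyl ketone arm (C8–C9) and an (E)-2-silyloxy-4-methyldiene arm (C6 to C2).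

Key step: step 10

Remark: eremophilane numbering is used for all bicyclic compounds (ring A = C1–C5 and C10, ring B = C5–C10); β is the face of the C5 methyl.
Assumption: (R)-4-benzyl-1,3-oxazolidin-2-one and (S)-pent-1-yn-3-ol are bought as single enantiomers.
Remark: trienone 15 and decalone 17 keep the TBS ether and the methyl ester; the design change is that the vinyl ketone is released last, by Grignard addition to a Weinreb amide, so nothing has to be deprotected or oxidised beside the dienol ether.

Step 1
Reactants: 1 prop-2-yn-1-ol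
Product: 3 (E)-3-iodo-2-methylprop-2-en-1-ol, via alkenylalane 2 (not isolated)
Conditions: Me3Al, Cp2ZrCl2 (cat.), CH2Cl2, 0 °C to rt; then I2, THF, −30 °C
Reagents that add atoms: trimethylaluminium, C[Al](C)C; iodine, II
Why: Zirconium-catalysed Negishi carboalumination should add methyl and aluminium syn across the alkyne with methyl on the internal carbon, and iodinolysis of the alkenyl–aluminium bond with retention then fixes the E vinyl iodide.

Step 2
Reactants: 3 (E)-3-iodo-2-methylprop-2-en-1-ol
Product: 4 (E)-3-bromo-1-iodo-2-methylprop-1-ene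
Conditions: CBr4, PPh3, CH2Cl2, 0 °C
Reagents that add atoms: tetrabromomethane, BrC(Br)(Br)Br
Why: An Appel reaction should convert the primary allylic alcohol into the bromide under neutral conditions without touching the vinyl iodide or the alkene geometry.

Step 3
Reactants: 5 succinic anhydride
Product: 6 4-[methoxy(methyl)amino]-4-oxobutanoic acid
Conditions: MeNHOMe·HCl, pyridine, CH2Cl2, 0 °C to rt
Reagents that add atoms: N,O-dimethylhydroxylamine hydrochloride, CNOC.Cl
Why: Aminolysis of the cyclic anhydride by the liberated hydroxylamine should open it once to the Weinreb half-amide acid.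

Step 4
Reactants: 6 4-[methoxy(methyl)amino]-4-oxobutanoic acid; 7 (R)-4-benzyl-1,3-oxazolidin-2-one
Product: 9 (R)-4-benzyl-3-{4-[methoxy(methyl)amino]-4-oxobutanoyl}-1,3-oxazolidin-2-one, via mixed pivalic anhydride 8 (not isolated)
Conditions: t-BuCOCl, Et3N, THF, −20 °C; then LiCl, 7, rt
Reagents that add atoms: none
Why: N-Acylation of the oxazolidinone through the mixed pivalic anhydride (LiCl/Et3N variant) is the standard entry to Evans imides and should leave the Weinreb amide alone.

Step 5
Reactants: 9 imide; 4 (E)-3-bromo-1-iodo-2-methylprop-1-ene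
Product: 10 (R)-4-benzyl-3-[(2R,4E)-5-iodo-2-{2-[methoxy(methyl)amino]-2-oxoethyl}-4-methylpent-4-enoyl]-1,3-oxazolidin-2-one
Conditions: NaN(SiMe3)2, THF, −78 °C; then 4, −78 to −40 °C
Reagents that add atoms: none
Why: Evans alkylation: the chelated Z sodium enolate of the imide (its α-CH2 is far more acidic than that of the amide) should be attacked by the allylic bromide on the face opposite the benzyl group, which sets C7 as R.

Step 6
Reactants: 10 alkylated imide
Product: 11 methyl (2R,4E)-5-iodo-2-{2-[methoxy(methyl)amino]-2-oxoethyl}-4-methylpent-4-enoate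
Conditions: MeMgBr, MeOH, CH2Cl2, 0 °C
Reagents that add atoms: methanol, CO
Why: Transesterification with magnesium methoxide should cleave the exocyclic imide carbonyl under weakly basic conditions that neither epimerise C7 nor attack the Weinreb amide.

Step 7
Reactants: 11 iodo ester
Product: 13 methyl (2R,4E)-2-{2-[methoxy(methyl)amino]-2-oxoethyl}-4-methyl-6-oxohept-4-enoate, via 2-ethoxydiene 12 (not isolated)
Conditions: CH2=C(OEt)SnBu3, Pd(PPh3)4 (cat.), LiCl, DMF, 80 °C; then 1 M HCl, THF, rt
Reagents that add atoms: tributyl(1-ethoxyvinyl)stannane, CCOC(=C)[Sn](CCCC)(CCCC)CCCC; water, O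
Why: Stille coupling of the alkenyl iodide with the acetyl-anion stannane proceeds with retention of the E geometry, and mild acid hydrolysis of the ethoxydiene should unmask the methyl enone.

Step 8
Reactants: 13 enone
Product: 14 methyl (2R,4E)-6-[(tert-butyldimethylsilyl)oxy]-2-{2-[methoxy(methyl)amino]-2-oxoethyl}-4-methylhepta-4,6-dienoate
Conditions: TBSOTf, Et3N, CH2Cl2, −78 to 0 °C
Reagents that add atoms: tert-butyldimethylsilyl trifluoromethanesulfonate, CC(C)(C)[Si](C)(C)OS(=O)(=O)C(F)(F)F
Why: Soft enolisation with silyl triflate and amine removes a proton from the α′-methyl of the O-silylated enone, which should give the cross-conjugated 2-silyloxydiene without disturbing the ester, the amide or the E alkene.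

Step 9
Reactants: 14 dienol ether Weinreb amide
Product: 15 methyl (2R,4E)-6-[(tert-butyldimethylsilyl)oxy]-4-methyl-2-(2-oxobut-3-enyl)hepta-4,6-dienoate (trienone)
Conditions: CH2=CHMgBr, THF, −78 to −20 °C; inverse quench into cold aq. NaHSO4; used at once
Reagents that add atoms: vinylmagnesium bromide, C=C[Mg]Br
Why: Weinreb ketone synthesis: the chelated tetrahedral adduct stops at mono-addition, the N-methoxy amide reacts before the α-branched methyl ester, and the inverse acidic quench should keep the liberated hydroxylamine from adding to the new vinyl ketone.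

Step 10
Reactants: 15 trienone
Product: 17 trans-fused decalone (Δ3 TBS enol ether; 5β-methyl; 7α-CO2Me; 9-oxo; 10α-H; 5R,7R,10R), via cis-fused C10 epimer 16 (not isolated)
Conditions: PhMe (0.01 M), BHT (cat.), 80 °C; then DBU (cat.), rt
Reagents that add atoms: none
Why: The electron-rich 2-silyloxydiene and the tethered enone should combine in a concerted, asynchronous [4+2] cycloaddition in which the C1–C2 bond (nucleophilic diene terminus to enone β-carbon) leads and the bond to the fully substituted C5 follows; the closest known reaction type is the type-1 intramolecular Diels–Alder reaction of 1,7,9-decatrien-3-ones and of 2-silyloxydienes with enones. Ring A closes as the six-membered cycloadduct ring, and ring B closes as a six-membered carbocycle through the four-atom tether C6–C9 that holds the dienophile carbonyl. C5 is controlled by the C7 stereocentre: in the exo-chair and endo-boat arrangements the tether leaves C5 on the side of the inside methyl and the C7 ester sits pseudo-equatorial, which places the new C5 methyl anti to the ester. C10 does not depend on the endo or exo mode, because the cis-fused adduct 16 epimerises through the C9 enol to the more stable trans-decalone under DBU, which does not touch C7. The step needs regiocontrol, secured by the tether and the matched polarity of C2 and C1, and diene-face control, secured by the equatorial preference of the C7 ester; because the Z-placed methyl on C5 strains the s-cis diene, the reaction is run dilute and only warm enough to cyclise, below the range of 1,5-hydrogen shift.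

Step 11
Reactants: 17 trans-fused decalone
Product: 18 silyloxycyclopropane ketone (α-face CH2 across C3–C4; 3β-OTBS; 4β-H; otherwise as 17)
Conditions: Et2Zn, CH2I2, CH2Cl2, 0 °C to rt
Reagents that add atoms: diiodomethane, ICI
Why: Furukawa-type Simmons–Smith cyclopropanation is fastest at the electron-rich silyl enol ether and should deliver CH2 to the α face, anti to the axial C5 methyl, while ketone and ester are inert to the zinc carbenoid.

Step 12
Reactants: 18 silyloxycyclopropane ketone
Product: 19 Δ8 enol triflate (C9–OTf; otherwise as 18)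
Conditions: KN(SiMe3)2, THF, −78 °C; then PhNTf2
Reagents that add atoms: N-phenylbis(trifluoromethanesulfonimide), O=S(=O)(N(c1ccccc1)S(=O)(=O)C(F)(F)F)C(F)(F)F
Why: Kinetic deprotonation with the hindered amide base occurs at the C8 methylene in preference to the C10 methine and the ester α-CH, and N-triflimide trapping should give the Δ8 enol triflate regioselectively.

Step 13
Reactants: 19 enol triflate
Product: 20 Δ8 alkene (C3–C4 silyloxycyclopropane; 7α-CO2Me)
Conditions: Pd(OAc)2 (cat.), PPh3, HCO2H, n-Bu3N, DMF, 60 °C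
Reagents that add atoms: none
Why: Palladium-catalysed formate reduction of an enol triflate (oxidative addition to zerovalent palladium, formate exchange, decarboxylation, reductive elimination) should replace OTf by H with the double bond held at C8–C9.

Step 14
Reactants: 20 Δ8 alkene
Product: 21 8α,9α-diol (C3–C4 silyloxycyclopropane; 7α-CO2Me)
Conditions: OsO4 (cat.), NMO, acetone/H2O, rt
Reagents that add atoms: osmium tetroxide, O=[Os](=O)(=O)=O; N-methylmorpholine N-oxide, C[N+]1([O-])CCOCC1; water, O
Why: Catalytic osmylation (Upjohn conditions) is a syn addition and should occur on the α face, away from the axial C5 methyl that shields the β face at C9, giving the 8α,9α-diol while the silyloxycyclopropane is inert.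

Step 15
Reactants: 21 diol
Product: 22 8α,9α-acetonide methyl ester
Conditions: Me2C(OMe)2, PPTS (cat.), CH2Cl2, rt
Reagents that add atoms: 2,2-dimethoxypropane, COC(C)(C)OC
Why: Transketalisation of the cis-diol with 2,2-dimethoxypropane under mild acid should give the five-membered acetonide without opening the silyloxycyclopropane.

Step 16
Reactants: 22 acetonide methyl ester
Product: 23 C7 N-methoxy-N-methylamide (acetonide; silyloxycyclopropane)
Conditions: MeNHOMe·HCl, i-PrMgCl, THF, −20 to 0 °C
Reagents that add atoms: N,O-dimethylhydroxylamine hydrochloride, CNOC.Cl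
Why: Aminolysis of the methyl ester with the magnesium amide of N,O-dimethylhydroxylamine is a standard, weakly basic route to Weinreb amides and should not enolise C7, which carries a β-oxygen.

Step 17
Reactants: 23 Weinreb amide
Product: 24 C7 methyl ketone (7α-acetyl; acetonide; silyloxycyclopropane)
Conditions: MeMgBr, THF, −20 to 0 °C
Reagents that add atoms: methylmagnesium bromide, C[Mg]Br
Why: Weinreb ketone synthesis with methylmagnesium bromide should stop at the methyl ketone because the chelated adduct survives until work-up.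

Step 18
Reactants: 24 methyl ketone
Product: 25 7α-isopropenyl acetonide (silyloxycyclopropane)
Conditions: Ph3PCH3Br, KOt-Bu, THF, 0 °C to rt
Reagents that add atoms: methyltriphenylphosphonium bromide, C[P+](c1ccccc1)(c1ccccc1)c1ccccc1.[Br-]
Why: Wittig methylenation of the methyl ketone should give the isopropenyl group, and any enolisation on the way occurs at the methyl side so that C7 and its β-oxygen stay in place.

Step 19
Reactants: 25 isopropenyl silyloxycyclopropane
Product: 28 4β-methyl-3-ketone (5β-methyl; 7α-isopropenyl; 8α,9α-acetonide; 10α-H), via cyclopropanol 26 (not isolated), via 4α-methyl ketone 27 (not isolated)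
Conditions: Bu4NF, THF, 0 °C to rt; then NaOMe, MeOH, rt
Reagents that add atoms: none
Why: Fluoride removes the silyl group, the cyclopropanolate opens at the C3–CH2 bond towards the less substituted carbanion (homoenolate protonation) to the 4-methyl-3-ketone, and methoxide should then equilibrate C4 to the equatorial 4β-methyl epimer, which has one gauche contact fewer than the axial one.

Step 20
Reactants: 28 4β-methyl-3-ketone
Product: 29 3β-alcohol (axial OH; 4β,5β-dimethyl; 7α-isopropenyl; 8α,9α-acetonide)
Conditions: LiBH(s-Bu)3, THF, −78 °C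
Reagents that add atoms: none
Why: The bulky trialkylborohydride attacks the C3 ketone along the equatorial trajectory, axial attack being blocked by the syn-axial C5 methyl, which should give the axial 3β-alcohol needed for the inverting esterification.

Step 21
Reactants: 30 (S)-pent-1-yn-3-ol
Product: 31 (S)-4-hydroxyhex-2-ynoic acid
Conditions: n-BuLi (2.2 equiv), THF, −78 °C; CO2; aq. HCl
Reagents that add atoms: carbon dioxide, O=C=O
Why: Double deprotonation gives the alkoxide–acetylide dianion, whose carbon terminus is carboxylated by CO2 (the O-carbonate reverts on acidification), leaving the carbinol stereocentre untouched.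

Step 22
Reactants: 31 (S)-4-hydroxyhex-2-ynoic acid
Product: 32 tert-butyl (S)-4-hydroxyhex-2-ynoate
Conditions: t-BuOC(=NH)CCl3, CH2Cl2/cyclohexane, rt
Reagents that add atoms: tert-butyl 2,2,2-trichloroacetimidate, CC(C)(C)OC(=N)C(Cl)(Cl)Cl
Why: The trichloroacetimidate esterifies the carboxylic acid under its own acid catalysis while the secondary alcohol, which would need a Lewis acid, should stay free.

Step 23
Reactants: 32 tert-butyl (S)-4-hydroxyhex-2-ynoate; 33 hex-2-ynoic acid
Product: 34 tert-butyl (S)-4-(hex-2-ynoyloxy)hex-2-ynoate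
Conditions: DIC, DMAP (cat.), CH2Cl2, 0 °C
Reagents that add atoms: none
Why: Steglich-type carbodiimide esterification of the secondary propargylic alcohol should proceed with retention at the carbinol carbon, and neither alkyne can isomerise geometrically.

Step 24
Reactants: 34 bis-ynoate
Product: 35 tert-butyl (2Z,4S)-4-[(2Z)-hex-2-enoyloxy]hex-2-enoate
Conditions: H2 (1 atm), Pd/CaCO3 poisoned with Pb(OAc)2, quinoline, EtOAc, rt
Reagents that add atoms: none
Why: Semihydrogenation over lead-poisoned palladium adds H2 syn to each alkyne and stops at the alkene, which should give both Z enoates in one operation with the oxygen already acylated so that no butenolide can form.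

Step 25
Reactants: 35 tert-butyl ester
Product: 36 (2Z,4S)-4-[(2Z)-hex-2-enoyloxy]hex-2-enoic acid
Conditions: TFA, CH2Cl2, 0 °C; used directly
Reagents that add atoms: none
Why: Acidolysis of the tert-butyl ester with loss of isobutene should free the acid without touching the two enoate esters or the Z alkenes.

Step 26
Reactants: 29 3β-alcohol; 36 side-chain acid
Product: 37 3α-ester acetonide (target with the 8α,9α-diol as acetonide)
Conditions: PPh3, DIAD, PhMe, 0 °C to rt
Reagents that add atoms: none
Why: Mitsunobu esterification displaces the activated axial C3 oxygen by the carboxylate with SN2 inversion to the equatorial 3α-ester, and because the acid is never activated as an acyl donor its Z alkenes and C4′ centre should stay intact.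

Step 27
Reactants: 37 3α-ester acetonide
Product: 38 target, (3R,4R,5R,7S,8R,9S,10R)-8,9-dihydroxyeremophil-11-en-3-yl (2Z,4S)-4-[(2Z)-hex-2-enoyloxy]hex-2-enoate
Conditions: AcOH/H2O (4:1), 40 °C
Reagents that add atoms: none
Why: Mild aqueous acid hydrolysis of the cis-fused acetonide should release the 8α,9α-diol while the two ester links, the Z enoates and the isopropenyl group survive.

Compound list
1 | prop-2-yn-1-ol | C#CCO | starting material
2 | alkenylalane, (E)-Me2Al–CH=C(CH3)–CH2–O–AlMe2 | C[Al](C)/C=C(\C)CO[Al](C)C | intermediate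
3 | (E)-3-iodo-2-methylprop-2-en-1-ol | OC/C(C)=C/I | intermediate
4 | (E)-3-bromo-1-iodo-2-methylprop-1-ene | BrC/C(C)=C/I | intermediate
5 | succinic anhydride | O=C1CCC(=O)O1 | starting material
6 | 4-[methoxy(methyl)amino]-4-oxobutanoic acid | CON(C)C(=O)CCC(=O)O | intermediate
7 | (R)-4-benzyl-1,3-oxazolidin-2-one | O=C1N[C@H](Cc2ccccc2)CO1 | starting material
8 | mixed pivalic anhydride of 6 | CON(C)C(=O)CCC(=O)OC(=O)C(C)(C)C | intermediate
9 | (R)-4-benzyl-3-{4-[methoxy(methyl)amino]-4-oxobutanoyl}-1,3-oxazolidin-2-one | CON(C)C(=O)CCC(=O)N1[C@H](Cc2ccccc2)COC1=O | intermediate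
10 | (R)-4-benzyl-3-[(2R,4E)-5-iodo-2-{2-[methoxy(methyl)amino]-2-oxoethyl}-4-methylpent-4-enoyl]-1,3-oxazolidin-2-one | CON(C)C(=O)C[C@@H](C/C(C)=C/I)C(=O)N1[C@H](Cc2ccccc2)COC1=O | intermediate
11 | methyl (2R,4E)-5-iodo-2-{2-[methoxy(methyl)amino]-2-oxoethyl}-4-methylpent-4-enoate | CON(C)C(=O)C[C@@H](C/C(C)=C/I)C(=O)OC | intermediate
12 | methyl (2R,4E)-6-ethoxy-2-{2-[methoxy(methyl)amino]-2-oxoethyl}-4-methylhepta-4,6-dienoate | CON(C)C(=O)C[C@@H](C/C(C)=C/C(=C)OCC)C(=O)OC | intermediate
13 | methyl (2R,4E)-2-{2-[methoxy(methyl)amino]-2-oxoethyl}-4-methyl-6-oxohept-4-enoate | CON(C)C(=O)C[C@@H](C/C(C)=C/C(C)=O)C(=O)OC | intermediate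
14 | methyl (2R,4E)-6-[(tert-butyldimethylsilyl)oxy]-2-{2-[methoxy(methyl)amino]-2-oxoethyl}-4-methylhepta-4,6-dienoate | CON(C)C(=O)C[C@@H](C/C(C)=C/C(=C)O[Si](C)(C)C(C)(C)C)C(=O)OC | intermediate
15 | methyl (2R,4E)-6-[(tert-butyldimethylsilyl)oxy]-4-methyl-2-(2-oxobut-3-enyl)hepta-4,6-dienoate (trienone) | COC(=O)[C@@H](CC(=O)C=C)C/C(C)=C/C(=C)O[Si](C)(C)C(C)(C)C | intermediate
16 | cis-fused cycloadduct (Δ3 TBS enol ether; 5β-methyl; 7α-CO2Me; 9-oxo; 10β-H) | COC(=O)[C@@H]1C[C@]2(C)C=C(O[Si](C)(C)C(C)(C)C)CC[C@@H]2C(=O)C1 | intermediate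
17 | trans-fused decalone (Δ3 TBS enol ether; 5β-methyl; 7α-CO2Me; 9-oxo; 10α-H; 5R,7R,10R) | COC(=O)[C@@H]1C[C@]2(C)C=C(O[Si](C)(C)C(C)(C)C)CC[C@H]2C(=O)C1 | intermediate
18 | silyloxycyclopropane ketone (α-CH2 across C3–C4; 3β-OTBS; 4β-H; 9-oxo; 7α-CO2Me) | COC(=O)[C@@H]1C[C@]2(C)[C@@H]3C[C@]3(O[Si](C)(C)C(C)(C)C)CC[C@H]2C(=O)C1 | intermediate
19 | Δ8 enol triflate of 18 (C9–OTf) | COC(=O)[C@@H]1C[C@]2(C)[C@@H]3C[C@]3(O[Si](C)(C)C(C)(C)C)CC[C@H]2C(OS(=O)(=O)C(F)(F)F)=C1 | intermediate
20 | Δ8 alkene (silyloxycyclopropane; 7α-CO2Me) | COC(=O)[C@@H]1C[C@]2(C)[C@@H]3C[C@]3(O[Si](C)(C)C(C)(C)C)CC[C@H]2C=C1 | intermediate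
21 | 8α,9α-diol (silyloxycyclopropane; 7α-CO2Me) | COC(=O)[C@@H]1C[C@]2(C)[C@@H]3C[C@]3(O[Si](C)(C)C(C)(C)C)CC[C@H]2[C@H](O)[C@@H]1O | intermediate
22 | 8α,9α-acetonide methyl ester | COC(=O)[C@@H]1C[C@]2(C)[C@@H]3C[C@]3(O[Si](C)(C)C(C)(C)C)CC[C@H]2[C@@H]4OC(C)(C)O[C@H]14 | intermediate
23 | C7 N-methoxy-N-methylamide | CON(C)C(=O)[C@@H]1C[C@]2(C)[C@@H]3C[C@]3(O[Si](C)(C)C(C)(C)C)CC[C@H]2[C@@H]4OC(C)(C)O[C@H]14 | intermediate
24 | C7 methyl ketone (7α-acetyl) | CC(=O)[C@@H]1C[C@]2(C)[C@@H]3C[C@]3(O[Si](C)(C)C(C)(C)C)CC[C@H]2[C@@H]4OC(C)(C)O[C@H]14 | intermediate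
25 | 7α-isopropenyl silyloxycyclopropane acetonide | C=C(C)[C@@H]1C[C@]2(C)[C@@H]3C[C@]3(O[Si](C)(C)C(C)(C)C)CC[C@H]2[C@@H]4OC(C)(C)O[C@H]14 | intermediate
26 | cyclopropanol (3β-OH; α-CH2 across C3–C4) | C=C(C)[C@@H]1C[C@]2(C)[C@@H]3C[C@]3(O)CC[C@H]2[C@@H]4OC(C)(C)O[C@H]14 | intermediate
27 | 4α-methyl-3-ketone (axial methyl) | C=C(C)[C@@H]1C[C@]2(C)[C@H](C)C(=O)CC[C@H]2[C@@H]3OC(C)(C)O[C@H]13 | intermediate
28 | 4β-methyl-3-ketone (equatorial methyl; 7α-isopropenyl; 8α,9α-acetonide) | C=C(C)[C@@H]1C[C@]2(C)[C@@H](C)C(=O)CC[C@H]2[C@@H]3OC(C)(C)O[C@H]13 | intermediate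
29 | 3β-alcohol (axial OH) | C=C(C)[C@@H]1C[C@]2(C)[C@@H](C)[C@@H](O)CC[C@H]2[C@@H]3OC(C)(C)O[C@H]13 | intermediate
30 | (S)-pent-1-yn-3-ol | C#C[C@@H](O)CC | starting material
31 | (S)-4-hydroxyhex-2-ynoic acid | OC(=O)C#C[C@@H](O)CC | intermediate
32 | tert-butyl (S)-4-hydroxyhex-2-ynoate | CC(C)(C)OC(=O)C#C[C@@H](O)CC | intermediate
33 | hex-2-ynoic acid | CCCC#CC(=O)O | starting material
34 | tert-butyl (S)-4-(hex-2-ynoyloxy)hex-2-ynoate | CC(C)(C)OC(=O)C#C[C@@H](OC(=O)C#CCCC)CC | intermediate
35 | tert-butyl (2Z,4S)-4-[(2Z)-hex-2-enoyloxy]hex-2-enoate | CC(C)(C)OC(=O)/C=C\[C@@H](OC(=O)/C=C\CCC)CC | intermediate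
36 | (2Z,4S)-4-[(2Z)-hex-2-enoyloxy]hex-2-enoic acid | OC(=O)/C=C\[C@@H](OC(=O)/C=C\CCC)CC | intermediate
37 | 3α-ester acetonide | C=C(C)[C@@H]1C[C@]2(C)[C@@H](C)[C@H](OC(=O)/C=C\[C@H](CC)OC(=O)/C=C\CCC)CC[C@H]2[C@@H]3OC(C)(C)O[C@H]13 | intermediate
38 | CNP0271544.1, (3R,4R,5R,7S,8R,9S,10R)-8,9-dihydroxyeremophil-11-en-3-yl (2Z,4S)-4-[(2Z)-hex-2-enoyloxy]hex-2-enoate | C=C(C)[C@@H]1C[C@]2(C)[C@@H](C)[C@H](OC(=O)/C=C\[C@H](CC)OC(=O)/C=C\CCC)CC[C@H]2[C@H](O)[C@@H]1O | target

Total step count: 27. Longest linear sequence: 20 steps (steps 3–20, 26 and 27, from succinic anhydride).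

Steps most likely to fail

Step 10. The cycloaddition may be sluggish at the fully substituted C5 terminus, whose inside methyl strains the s-cis diene. The endo-chair pathway, in which the diene lies axial over the forming ring B, may then take over and join C5 syn to the C7 ester, so the diene face would be chosen the wrong way.

Step 26. The activated axial C3 oxygen may undergo anti elimination towards C2 or C4 instead of substitution, since the centre is flanked by the C4 methine and a syn-axial methyl. The fallback sets out from ketone 28 and comes back at 37. Dissolving-metal reduction (Li, liquid NH3, t-BuOH, THF, −78 °C) gives the thermodynamically preferred equatorial 3α-alcohol F1. This is acylated with acid 36 with retention under Yamaguchi conditions (2,4,6-trichlorobenzoyl chloride, Et3N, then DMAP, PhMe) to give 37.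

Step 9. The Grignard reagent may over-add to the ketone or the ester, the liberated N,O-dimethylhydroxylamine may add to the new enone during work-up, or the acidic quench may hydrolyse the dienol ether. The fallback sets out from 14 and comes back at 15. The Weinreb amide is reduced with i-Bu2AlH (THF, −78 °C), faster than the hindered methyl ester, to the aldehyde F2, and the amine is washed out at this stage. CH2=CHMgBr at −78 °C adds to the aldehyde only, giving the allylic alcohol F3 as a mixture of C9 epimers. Dess–Martin periodinane buffered with NaHCO3 then oxidises it to 15.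

Further compounds
F1 | step 26 | 3α-alcohol (equatorial OH; 4β,5β-dimethyl; 7α-isopropenyl; 8α,9α-acetonide) | C=C(C)[C@@H]1C[C@]2(C)[C@@H](C)[C@H](O)CC[C@H]2[C@@H]3OC(C)(C)O[C@H]13
F2 | step 9 | methyl (2R,4E)-6-[(tert-butyldimethylsilyl)oxy]-4-methyl-2-(2-oxoethyl)hepta-4,6-dienoate | O=CC[C@@H](C/C(C)=C/C(=C)O[Si](C)(C)C(C)(C)C)C(=O)OC
F3 | step 9 | methyl (2R,4E)-6-[(tert-butyldimethylsilyl)oxy]-2-(2-hydroxybut-3-enyl)-4-methylhepta-4,6-dienoate (carbinol epimers) | C=CC(O)C[C@@H](C/C(C)=C/C(=C)O[Si](C)(C)C(C)(C)C)C(=O)OC
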